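## Structural features

The target is a 2,3-dihydrobenzofuran: benzene ring A is fused at C3a–C7a to dihydrofuran ring B (O1, C2, C3). C5 of ring A, para to O1, carries an (E)-propenoic acid. C2 of ring B carries a three-carbon chain whose C1' bears a methyl group and whose C2' is the CH2O of an (E)-4-hydroxycinnamate ester. The only stereocentres, C2 (S) and C1' (S), are directly bonded; on the zigzag C3–C2–C1'–C2', O1 and the methyl group are syn, the pattern of a syn aldol. Fragile groups are the two cinnamate-type Michael acceptors, the free phenol, the free acid and the primary ester, so strongly basic or reducing conditions are excluded late in the sequence. A latent weakness appears whenever C1' is alpha to a carbonyl group: O1 is then a beta-aryloxy leaving group, and enolisation can open ring B and scramble both centres. The real difficulty is the contiguous C2/C1' pair next to a C3 that has no functional handle. That bare benzylic CH2 at C3, ortho to O1 on ring A, is the exocyclic terminus of an ortho-quinone methide. The key step uses it: C3 and O1 are the ends of a four-atom unit, and C2 is added as one carbon that already carries C1' as the alpha carbon of an acrylate (its =CH2 the future methyl, its ester carbon the future C2').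

## Logic of the disconnections

**16 to 14 + 15.** The aryl–vinyl bond between C5 of ring A and the beta carbon of the propenoic acid is cut. Attaching this most polar side chain last by a Heck reaction means no carboxyl protecting group is needed. The gain is one conjugated acid less in 14, with 15 as the simplest three-carbon partner. The demand is that the C5–Br bond survives every earlier step from 1 onward. The coupling must also tolerate a free phenol, a free acid and the ester of 14, and must take the terminal alkene of 15 in preference to the disubstituted alkene already present.

**14 to 12 + 13.** The ester linkage is cut between C2' and the carboxylate oxygen. This separates the whole aromatic acyl part as unprotected 13 and leaves a small bromo alcohol carrying both stereocentres. The forward step activates the alcohol, not the acid. The demand is chemoselectivity: the carboxyl group of 13 must react and its phenol must not.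

**12 to 11 to 10.** No skeletal bond is cut. The C2' alcohol is traced to the carboxylic acid 11, and the C1'–H bond of 11 to the C1'=CH2 double bond of 10. This removes C1' as a stereocentre and leaves a single centre, C2. The demand is that hydrogen adds to the Si face of C1', so that O1 and the methyl group end up syn. Chelation of a cationic metal by O1 would favour the anti isomer, so the catalyst must hold the substrate through its carboxylate and override the neighbouring centre. The catalyst must also be homogeneous, so that the aryl bromide and the allylic C2–O1 bond survive.

**10 to 9.** The acid is traced to its ethyl ester. The ester is what the annulation delivers, but only the free acid offers the carboxylate handle needed for the hydrogenation. The demand is that hydroxide attacks the ester carbonyl and does not add to the acrylate in the SN2' sense, which would expel O1 and open ring B.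

**9 to 2 + 5.** Both bonds to C2 within ring B are cut, C2–C3 and O1–C2. Ring B, two skeletal bonds and the C2 stereocentre disappear in one operation. What remains is a phenol carrying a benzylic leaving group and an allylic sulfonium salt, neither with a stereocentre on carbon apart from the chiral sulfide. The demand is threefold: face selectivity at the ylide carbon, reaction through the ylide alpha carbon and not the gamma carbon, and ring closure faster than epimerisation of the intermediate.

**5 to 3 + 4, and 2 to 1.** The S–CH2 bond of 5 and the benzylic C–S bond of 2 are cut. The salt is made and isolated beforehand with a non-nucleophilic counter-ion. This is a deliberate change from forming it in the annulation flask, where the phenoxide of 2 would meet free 3 and be O-allylated, and where bromide could reverse the salt formation. The demand on the route to 2 is that the benzylic alcohol of 1 ionises under acid without self-condensation of the phenol.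

## Other disconnections considered

**Alternative 1:** The cut runs through ring A at C3a–C4 and C7a–C7; ring B is kept and the benzene ring is built last. Forward, methyl coumalate A1 and the lactone-derived ketene acetal A2 would be heated together. An inverse-demand [4+2] addition, decarboxylative cycloreversion and loss of the methoxy group would aromatise the adduct to the benzoate A3.
- In its favour: the polarisation of both partners fixes the regiochemistry and places the ester at C5, no metal is needed, and both stereocentres arrive complete in A2.
- Against it here: A2 is a hydrolytically sensitive cyclic ketene acetal. It must be made from a gamma-lactone that already holds the syn C2/C1' pair, which needs its own multi-step asymmetric synthesis. After the key step the C5 ester of A3 must be reduced, reoxidised and homologated to the propenoic acid, and the silyl ether removed.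
- Structure: the alternative is better, because neither stereocentre is created or endangered in the ring-forming step.
- Mechanism: a thermal pericyclic cascade has fewer chemoselectivity questions than an ylide annulation, which is also a point for the alternative.
- Step economy: it is clearly worse, about twelve steps against eight, with two redox corrections at C5.

**Alternative 2:** The cut is C3–C3a together with C7a–O1, so ring B is closed onto an intact arene. Forward, aryl iodide A4 and epoxide A5 would react in a Catellani-type relay with Pd(OAc)2, a biaryl dialkylphosphine, a bridgehead-substituted norbornene and a carbonate base. Ortho alkylation by the epoxide CH2 and ipso C–O coupling would give A6.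
- In its favour: the union is convergent, and the epoxide C–O bond at the stereocentre is never broken, so C2 is carried in with retention. The acetal of A6 is a masked aldehyde that a Knoevenagel–Doebner condensation would turn directly into the propenoic acid.
- Against it here: A5, with two adjacent stereocentres, needs about five steps from the chiral pool, including a diastereoselective epoxide synthesis. An aryl iodide without an ortho substituent depends on the special norbornene to stop after one ortho alkylation. Acetal and ether protecting groups must be removed afterwards.
- Structure: the alternative is better on stereochemical certainty, since no stereocentre is made in the key step.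
- Mechanism: it is at least the equal of the chosen plan, because annulation of aryl iodides with alkyl-substituted epoxides is closer to established scope than the ylide step proposed here.
- Step economy: it is worse, about eleven steps, and it requires protecting groups where the chosen route uses none.

**Alternative 3:** The cut is the single bond C2–C3. Forward, base would convert tosylhydrazone A7 into the diazo compound. A chiral amidoporphyrin complex of divalent cobalt, Co(Por*), would turn this into a benzylic carbene radical, which abstracts hydrogen from the O–CH2 group and recombines to give A8.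
- In its favour: A7 would be available in about four steps from 5-bromo-2-hydroxybenzaldehyde A9 and a chiral-pool C4 alcohol. C1' comes from the chiral pool with no risk of epimerisation. Desilylation of A8 gives 12 directly, so the endgame is the same as in the chosen plan.
- Against it here: C2 is created at an unactivated O–CH2 group next to an existing stereocentre, so catalyst and substrate preferences may be matched or mismatched. Abstraction of the tertiary C1'–H, which would lead to a six-membered ring, competes. The catalyst is a specialised porphyrin that must be synthesised.
- Structure: the alternative is better at C1', because it avoids the hydrogenation of the chosen plan.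
- Mechanism: the two are equal. Both rely on reagent-controlled creation of C2 on a substrate outside demonstrated scope.
- Step economy: the alternative is equal, about eight steps, but it needs silyl protection and a non-commercial catalyst.

Key step: step 3

Assumption: S-allylation of 4 on its exo lone pair and approach of 6 to the ylide face on the C5–H side are taken to translate the (1R,4R,5R) sulfide into (S)-9; if the sense proves opposite, the (1S,4S,5S) sulfide is used with no other change.

## Route

Step 1
Reactants: 1 5-bromo-2-hydroxybenzyl alcohol
Product: 2 4-bromo-2-[(4-methylphenyl)sulfonylmethyl]phenol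
Conditions: p-TolSO2Na (1.5 equiv), HCO2H/H2O (1:1), 50 °C
Reagents that add atoms: sodium p-toluenesulfinate, Cc1ccc(cc1)S(=O)[O-].[Na+]
Why: Acid-promoted ionisation of the salicyl alcohol and S-alkylation of the soft sulfinate anion (benzylic substitution by sulfinate) should give the sulfone, which is the thermodynamic product over the sulfinate ester; the para bromine blocks one site of self-condensation.

Step 2
Reactants: 3 ethyl 2-(bromomethyl)acrylate; 4 (1R,4R,5R)-isothiocineole (commercially available in both enantiomeric forms)
Product: 5 (1R,4R,5R)-6-[2-(ethoxycarbonyl)prop-2-en-1-yl]-4,7,7-trimethyl-6-thiabicyclo[3.2.1]octan-6-ium tetrafluoroborate, S-allyl group exo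
Conditions: NaBF4 (2 equiv), CH2Cl2/H2O, rt
Reagents that add atoms: sodium tetrafluoroborate, [Na+].F[B-](F)(F)F
Why: S-Allylation of the sulfide (SN2 and SN2' give the same salt) should occur on the exposed exo lone pair to give one sulfonium diastereomer, and exchange of bromide for tetrafluoroborate prevents reversal and gives a storable salt.

Step 3
Reactants: 2 4-bromo-2-[(4-methylphenyl)sulfonylmethyl]phenol; 5 the sulfonium tetrafluoroborate
Product: 9 ethyl 2-[(2S)-5-bromo-2,3-dihydro-1-benzofuran-2-yl]prop-2-enoate, via ortho-quinone methide 6 (not isolated), via sulfonium ylide 7 (not isolated), via phenoxide–sulfonium betaine 8 (not isolated)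
Conditions: Cs2CO3 (3 equiv), CH2Cl2, −20 → 0 °C; 2 added over 4 h to 5 (1.3 equiv) and base
Reagents that add atoms: none
Why: Proposed new method: Cs2CO3 deprotonates 2, whose phenoxide expels p-toluenesulfinate to give ortho-quinone methide 6, and also deprotonates 5 at its S–CH2 group to give allylic ylide 7. The ylide alpha carbon adds to the exocyclic CH2 of 6 (C2–C3), ring A rearomatises to betaine 8, and the phenoxide of 8 displaces the sulfonium group at that same carbon with inversion (O1–C2, 5-exo-tet), releasing sulfide 4. The closest known reaction type is the [4+1] annulation of in situ ortho-quinone methides with carbonyl-stabilised sulfonium ylides to 2-substituted 2,3-dihydrobenzofurans, combined with chiral-sulfide control of ylide face selectivity in epoxidation and cyclopropanation; new is the 2-carbethoxyallyl ylide on an isothiocineole sulfonium centre. C2 is the only new stereocentre and its configuration is decided in the C–C bond-forming step: in 7 the vinyl group should point away from the C7 gem-dimethyl group, which also screens one face of the ylide carbon, so that 6 adds from the C5–H side to give (R)-8 and, after inversion, (S)-9. Because the methide terminus is an unsubstituted CH2, no second stereocentre and no diastereoselectivity question arises. Attack through the alpha carbon is expected because the charge is concentrated next to sulfur and because gamma attack would leave a vinylsulfonium that cannot close a five-membered ring. The preformed, bromide-free salt 5 and slow addition of 2 keep free allyl bromide and excess phenoxide out of the flask, which should suppress O-allylation of the phenoxide and self-condensation of 6. The intramolecular SN2 closure should be faster than deprotonation–reprotonation at the sulfonium-bearing carbon of 8, so the configuration set in the addition is carried into 9.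

Step 4
Reactants: 9 ethyl 2-[(2S)-5-bromo-2,3-dihydro-1-benzofuran-2-yl]prop-2-enoate
Product: 10 2-[(2S)-5-bromo-2,3-dihydro-1-benzofuran-2-yl]prop-2-enoic acid
Conditions: LiOH·H2O (2 equiv), THF/H2O (3:1), 0 °C → rt; then 1 M HCl
Reagents that add atoms: lithium hydroxide, [Li+].[OH-]
Why: Saponification of the ethyl ester by acyl–oxygen cleavage; the carboxylate formed is no longer a Michael acceptor, which limits SN2'-type opening of ring B, and C2 carries no acidifying group and should keep its configuration.

Step 5
Reactants: 10 2-[(2S)-5-bromo-2,3-dihydro-1-benzofuran-2-yl]prop-2-enoic acid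
Product: 11 (2R)-2-[(2S)-5-bromo-2,3-dihydro-1-benzofuran-2-yl]propanoic acid
Conditions: H2 (100 atm), Ru(OAc)2[(R)-BINAP] (1 mol%), MeOH, 25 °C
Reagents that add atoms: none
Why: Carboxylate-directed asymmetric hydrogenation of an alpha-substituted acrylic acid: the substrate exchanges onto ruthenium as its carboxylate and hydrogen should be delivered to the Si face of C1', giving the (R)-acid in which O1 and the methyl group are syn. The sense is predicted from 2-arylacrylic acids, for which the (S)-BINAP complex is known to favour (S)-acids, with C2 here taking the place of the aryl group; the homogeneous catalyst leaves the aryl bromide and the allylic C2–O1 bond intact.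

Step 6
Reactants: 11 (2R)-2-[(2S)-5-bromo-2,3-dihydro-1-benzofuran-2-yl]propanoic acid
Product: 12 (2S)-2-[(2S)-5-bromo-2,3-dihydro-1-benzofuran-2-yl]propan-1-ol
Conditions: BH3·THF (2 equiv), THF, 0 °C → rt; aqueous work-up
Reagents that add atoms: none
Why: Borane reduces the carboxylic acid through an acyloxyborane without base, so C1' cannot enolise and ring B cannot open by beta-elimination; the C1' descriptor changes from R to S only because the CIP priorities change, not the geometry.

Step 7
Reactants: 12 (2S)-2-[(2S)-5-bromo-2,3-dihydro-1-benzofuran-2-yl]propan-1-ol; 13 p-coumaric acid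
Product: 14 (2S)-2-[(2S)-5-bromo-2,3-dihydro-1-benzofuran-2-yl]propyl (2E)-3-(4-hydroxyphenyl)prop-2-enoate
Conditions: PPh3 (1.3 equiv), DIAD (1.3 equiv), THF, 0 °C → rt
Reagents that add atoms: none
Why: Mitsunobu esterification: the carboxylic acid (pKa about 4.5) protonates the phosphine–azodicarboxylate adduct and its carboxylate attacks the alkoxyphosphonium ion of the primary alcohol, while the far less acidic phenol is not expected to compete; C2' is not stereogenic, so inversion is irrelevant.

Step 8
Reactants: 14 (2S)-2-[(2S)-5-bromo-2,3-dihydro-1-benzofuran-2-yl]propyl (2E)-3-(4-hydroxyphenyl)prop-2-enoate; 15 acrylic acid (3 equiv)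
Product: 16 (2E)-3-[(2S)-2-{(2S)-1-[(2E)-3-(4-hydroxyphenyl)prop-2-enoyloxy]propan-2-yl}-2,3-dihydro-1-benzofuran-5-yl]prop-2-enoic acid
Conditions: Pd(OAc)2 (5 mol%), P(o-tol)3 (10 mol%), Et3N (4 equiv), DMF, 100 °C
Reagents that add atoms: none
Why: Mizoroki–Heck reaction: zerovalent palladium formed in situ inserts into the C5–Br bond, syn insertion of the acrylate and beta-hydride elimination should give the E alkene, and the terminal alkene of 15 reacts far faster than the disubstituted cinnamate alkene of 14; neither stereocentre is acidic under these conditions.

## Compound list

1 | 5-bromo-2-hydroxybenzyl alcohol [4-bromo-2-(hydroxymethyl)phenol] | OCc1cc(Br)ccc1O | starting material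
2 | 4-bromo-2-[(4-methylphenyl)sulfonylmethyl]phenol | Cc1ccc(cc1)S(=O)(=O)Cc1cc(Br)ccc1O | intermediate
3 | ethyl 2-(bromomethyl)acrylate [ethyl 2-(bromomethyl)prop-2-enoate] | C=C(CBr)C(=O)OCC | starting material
4 | (1R,4R,5R)-isothiocineole [(1R,4R,5R)-4,7,7-trimethyl-6-thiabicyclo[3.2.1]octane] | C[C@@H]1CC[C@@H]2C[C@H]1SC2(C)C | starting material
5 | (1R,4R,5R)-6-[2-(ethoxycarbonyl)prop-2-en-1-yl]-4,7,7-trimethyl-6-thiabicyclo[3.2.1]octan-6-ium tetrafluoroborate, S-allyl group exo | C[C@@H]1CC[C@@H]2C[C@H]1[S@@+](CC(=C)C(=O)OCC)C2(C)C.F[B-](F)(F)F | intermediate
6 | 4-bromo-6-methylidenecyclohexa-2,4-dien-1-one (ortho-quinone methide) | C=C1C=C(Br)C=CC1=O | intermediate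
7 | sulfonium ylide of 5: (1R,4R,5R)-4,7,7-trimethyl-6-thiabicyclo[3.2.1]octan-6-ium-6-yl 2-(ethoxycarbonyl)prop-2-en-1-ylide, ylide carbon exo on sulfur | C[C@@H]1CC[C@@H]2C[C@H]1[S@@+]([CH-]C(=C)C(=O)OCC)C2(C)C | intermediate
8 | 4-bromo-2-[(2R)-3-(ethoxycarbonyl)-2-{(1R,4R,5R)-4,7,7-trimethyl-6-thiabicyclo[3.2.1]octan-6-ium-6-yl}but-3-en-1-yl]phenolate (betaine) | C[C@@H]1CC[C@@H]2C[C@H]1[S@@+]([C@H](Cc3cc(Br)ccc3[O-])C(=C)C(=O)OCC)C2(C)C | intermediate
9 | ethyl 2-[(2S)-5-bromo-2,3-dihydro-1-benzofuran-2-yl]prop-2-enoate | C=C(C(=O)OCC)[C@@H]1Cc2cc(Br)ccc2O1 | intermediate
10 | 2-[(2S)-5-bromo-2,3-dihydro-1-benzofuran-2-yl]prop-2-enoic acid | C=C(C(=O)O)[C@@H]1Cc2cc(Br)ccc2O1 | intermediate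
11 | (2R)-2-[(2S)-5-bromo-2,3-dihydro-1-benzofuran-2-yl]propanoic acid | C[C@@H](C(=O)O)[C@@H]1Cc2cc(Br)ccc2O1 | intermediate
12 | (2S)-2-[(2S)-5-bromo-2,3-dihydro-1-benzofuran-2-yl]propan-1-ol | C[C@@H](CO)[C@@H]1Cc2cc(Br)ccc2O1 | intermediate
13 | p-coumaric acid [(2E)-3-(4-hydroxyphenyl)prop-2-enoic acid] | O=C(O)/C=C/c1ccc(O)cc1 | starting material
14 | (2S)-2-[(2S)-5-bromo-2,3-dihydro-1-benzofuran-2-yl]propyl (2E)-3-(4-hydroxyphenyl)prop-2-enoate | C[C@@H](COC(=O)/C=C/c1ccc(O)cc1)[C@@H]1Cc2cc(Br)ccc2O1 | intermediate
15 | acrylic acid (prop-2-enoic acid) | C=CC(=O)O | starting material
16 | (2E)-3-[(2S)-2-{(2S)-1-[(2E)-3-(4-hydroxyphenyl)prop-2-enoyloxy]propan-2-yl}-2,3-dihydro-1-benzofuran-5-yl]prop-2-enoic acid (CNP0224846.1) | C[C@@H](COC(=O)/C=C/c1ccc(O)cc1)[C@@H]1Cc2cc(/C=C/C(=O)O)ccc2O1 | target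

## Step count and least certain steps

Total step count: 8. Longest linear sequence: 7 (steps 1, 3, 4, 5, 6, 7, 8); step 2 is a one-step branch.

**Step 3 (key step, proposed new method).**
- Most likely failure: poor facial selectivity at the ylide carbon. The unsubstituted methide terminus of 6 is small and gives the sulfonium scaffold little to discriminate, and the ester-bearing allyl ylide is more delocalised than the benzyl ylides for which this sulfide is established.
- Further risks: material may be lost by SN2' O-allylation of the phenoxide of 2 by 5, by gamma attack of 7, or by self-condensation of 6. The released sulfide 4 could also reopen ring B of 9 by SN2' addition and erode the configuration.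
- Fallback: it sets out from 10 of insufficient enantiomeric purity (9 from step 3, saponified as in step 4) and comes back at 10 as the single enantiomer. The acid is combined with 1-phenylethylamine (one enantiomer, of the handedness that precipitates (S)-10) in aqueous ethanol, and the less soluble salt, 1-phenylethylammonium 2-[(2S)-5-bromo-2,3-dihydro-1-benzofuran-2-yl]prop-2-enoate F1, is crystallised to constant rotation. The diastereomeric salt 1-phenylethylammonium 2-[(2R)-5-bromo-2,3-dihydro-1-benzofuran-2-yl]prop-2-enoate F2 stays in the mother liquor. Acidification of F1 returns 10. Classical resolution of a carboxylic acid through diastereomeric ammonium salts is known chemistry, and it replaces reagent control by separation.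

**Step 5.**
- Most likely failure: mismatched double stereodifferentiation. The existing C2 centre, and weak coordination of the metal by O1 (which favours the anti isomer), may oppose the catalyst, giving incomplete diastereoselectivity. Metal hydride isomerisation of the 1,1-disubstituted alkene into conjugation with O1 would also destroy C2.
- Fallback: it sets out from 9 and comes back at 12. The ester is reduced with (i-Bu)2AlH in CH2Cl2 at −78 °C to 2-[(2S)-5-bromo-2,3-dihydro-1-benzofuran-2-yl]prop-2-en-1-ol F3. The hydrogenation is then run on this allylic alcohol with Ru(OAc)2[BINAP] in MeOH, the ligand enantiomer being chosen to match the substrate, so that the primary hydroxyl group becomes the directing group. This changes both the substrate class and the binding group, and saves one step.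

**Step 8.**
- Most likely failure: slow oxidative addition into the electron-rich C5–Br bond para to O1, with competing reductive debromination and catalyst decomposition, in the presence of a free phenol and a free acid. Purification of the polar product from phosphine and palladium residues falls at the last step.
- Fallback: it sets out from 12 and comes back at 16, with the acid carried in protected form and the order of events changed. A Heck reaction of 12 with tert-butyl acrylate under the same Pd(OAc)2/P(o-tol)3/Et3N conditions gives tert-butyl (2E)-3-{(2S)-2-[(2S)-1-hydroxypropan-2-yl]-2,3-dihydro-1-benzofuran-5-yl}prop-2-enoate F4. Mitsunobu esterification with 13, as in step 7, gives tert-butyl (2E)-3-[(2S)-2-{(2S)-1-[(2E)-3-(4-hydroxyphenyl)prop-2-enoyloxy]propan-2-yl}-2,3-dihydro-1-benzofuran-5-yl]prop-2-enoate F5. CF3CO2H in CH2Cl2 with anisole as cation scavenger then cleaves the tert-butyl ester to 16.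

**Step 7.**
- Most likely failure: competing alkylation of the phenol of 13 or of the product, giving aryl ethers and oligomeric material, and difficult removal of the phosphine oxide and hydrazine by-products from a phenolic ester.
- Fallback: it sets out from 12 (with 13 as the source of the acyl part) and comes back at 14, activating the acid instead of the alcohol. Acetylation of 13 with Ac2O/pyridine gives (2E)-3-(4-acetoxyphenyl)prop-2-enoic acid F6. Carbodiimide coupling with 12 (N-(3-dimethylaminopropyl)-N'-ethylcarbodiimide hydrochloride, DMAP, CH2Cl2) gives (2S)-2-[(2S)-5-bromo-2,3-dihydro-1-benzofuran-2-yl]propyl (2E)-3-(4-acetoxyphenyl)prop-2-enoate F7. The phenolic acetate is then removed selectively with NH4OAc in aqueous MeOH to give 14.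

**Step 1.**
- Most likely failure: acid-induced self-condensation of the salicyl alcohol through its free ortho position, and attack of the ambident sulfinate through oxygen, giving an unstable sulfinate ester.
- Fallback: it sets out from 1 and comes back at 2 by forming the C–S bond with a thiol and oxidising afterwards. Reaction of 1 with 4-methylbenzenethiol and catalytic p-toluenesulfonic acid in toluene at 60 °C gives 4-bromo-2-{[(4-methylphenyl)sulfanyl]methyl}phenol F8. Oxidation with H2O2 and catalytic Na2WO4 in MeOH gives 2.

## Further compounds

F1 | step 3 | 1-phenylethylammonium 2-[(2S)-5-bromo-2,3-dihydro-1-benzofuran-2-yl]prop-2-enoate (the cation, the same single enantiomer in F1 and F2, is written without its configuration in both structures) | CC([NH3+])c1ccccc1.[O-]C(=O)C(=C)[C@@H]1Cc2cc(Br)ccc2O1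
F2 | step 3 | 1-phenylethylammonium 2-[(2R)-5-bromo-2,3-dihydro-1-benzofuran-2-yl]prop-2-enoate | CC([NH3+])c1ccccc1.[O-]C(=O)C(=C)[C@H]1Cc2cc(Br)ccc2O1
F3 | step 5 | 2-[(2S)-5-bromo-2,3-dihydro-1-benzofuran-2-yl]prop-2-en-1-ol | C=C(CO)[C@@H]1Cc2cc(Br)ccc2O1
F4 | step 8 | tert-butyl (2E)-3-{(2S)-2-[(2S)-1-hydroxypropan-2-yl]-2,3-dihydro-1-benzofuran-5-yl}prop-2-enoate | C[C@@H](CO)[C@@H]1Cc2cc(/C=C/C(=O)OC(C)(C)C)ccc2O1
F5 | step 8 | tert-butyl (2E)-3-[(2S)-2-{(2S)-1-[(2E)-3-(4-hydroxyphenyl)prop-2-enoyloxy]propan-2-yl}-2,3-dihydro-1-benzofuran-5-yl]prop-2-enoate | C[C@@H](COC(=O)/C=C/c1ccc(O)cc1)[C@@H]1Cc2cc(/C=C/C(=O)OC(C)(C)C)ccc2O1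
F6 | step 7 | (2E)-3-(4-acetoxyphenyl)prop-2-enoic acid | CC(=O)Oc1ccc(/C=C/C(=O)O)cc1
F7 | step 7 | (2S)-2-[(2S)-5-bromo-2,3-dihydro-1-benzofuran-2-yl]propyl (2E)-3-(4-acetoxyphenyl)prop-2-enoate | C[C@@H](COC(=O)/C=C/c1ccc(OC(C)=O)cc1)[C@@H]1Cc2cc(Br)ccc2O1
F8 | step 1 | 4-bromo-2-{[(4-methylphenyl)sulfanyl]methyl}phenol | Cc1ccc(SCc2cc(Br)ccc2O)cc1
A1 | alternative 1 | methyl coumalate (methyl 2-oxo-2H-pyran-5-carboxylate) | COC(=O)C1=COC(=O)C=C1
A2 | alternative 1 | tert-butyl{(2S)-2-[(2S)-5-methoxy-2,3-dihydrofuran-2-yl]propoxy}dimethylsilane | C[C@@H](CO[Si](C)(C)C(C)(C)C)[C@@H]1CC=C(OC)O1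
A3 | alternative 1 | methyl (2S)-2-[(2S)-1-(tert-butyldimethylsilyloxy)propan-2-yl]-2,3-dihydro-1-benzofuran-5-carboxylate | C[C@@H](CO[Si](C)(C)C(C)(C)C)[C@@H]1Cc2cc(C(=O)OC)ccc2O1
A4 | alternative 2 | 1-(dimethoxymethyl)-4-iodobenzene | COC(OC)c1ccc(I)cc1
A5 | alternative 2 | (2R)-2-{(2S)-1-[(4-methoxyphenyl)methoxy]propan-2-yl}oxirane | C[C@@H](COCc1ccc(OC)cc1)[C@@H]1CO1
A6 | alternative 2 | (2S)-5-(dimethoxymethyl)-2-{(2S)-1-[(4-methoxyphenyl)methoxy]propan-2-yl}-2,3-dihydro-1-benzofuran | C[C@@H](COCc3ccc(OC)cc3)[C@@H]1Cc2cc(C(OC)OC)ccc2O1
A7 | alternative 3 | N'-[(E)-{5-bromo-2-[(2R)-3-(tert-butyldimethylsilyloxy)-2-methylpropoxy]phenyl}methylidene]-4-methylbenzenesulfonohydrazide | C[C@@H](CO[Si](C)(C)C(C)(C)C)COc1ccc(Br)cc1/C=N/NS(=O)(=O)c1ccc(C)cc1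
A8 | alternative 3 | tert-butyl{(2S)-2-[(2S)-5-bromo-2,3-dihydro-1-benzofuran-2-yl]propoxy}dimethylsilane | C[C@@H](CO[Si](C)(C)C(C)(C)C)[C@@H]1Cc2cc(Br)ccc2O1
A9 | alternative 3 | 5-bromo-2-hydroxybenzaldehyde | O=Cc1cc(Br)ccc1O
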